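**Retrosynthetic overview**
- Target ⇐ double desilylation ⇐ acylation of the C-4 allylic alcohol with 4-(silyloxy)benzoyl chloride (fragment 3, three steps from 4-hydroxybenzoic acid); C-4 carbinol ⇐ convex-face Luche reduction; cis-2,3-diol monoacetate ⇐ convex-face OsO4 dihydroxylation.
- Seven-membered ring (closed last) ⇐ ring-closing metathesis of a cyclopentene that carries a vinyl ketone arm and a methallyl carbinol arm, cis on adjacent carbons.
- Vinyl carbinol arm at C-3a ⇐ [2,3]-Wittig rearrangement of the allyl ether of a CBS-derived cyclopentenol (chirality transfer; moves the ring alkene to C-2/C-3).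
- C-8 carbinol ⇐ Brown methallylboration of a quaternary aldehyde with the borane from (+)-α-pinene and methallyl chloride (fragment 2, four steps).
- Five-membered ring is bought as 3-methylcyclopent-2-en-1-one (fragment 1): asymmetric conjugate alkenylation (quaternary centre), aldol/isomerisation (isopropyl enone), ozonolysis.

Assumption: the SMILES is taken as drawn, i.e. a cis-fused hydroazulene (8a-CH3 and 3a-H on the same face), 2S,3R,3aR,4S,8S,8aS in azulene numbering, which is used for all bicyclic names.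

**Step 1**
Reactants: 1 3-methylcyclopent-2-en-1-one; 2 3,3-dimethylbut-1-yne
Product: 4 (3R)-3-[(1E)-3,3-dimethylbut-1-en-1-yl]-3-methylcyclopentan-1-one, via alkenylalane 3 (not isolated)
Conditions: 2, iBu2AlH (1.5 equiv each), hexane, 55 °C, 4 h; then 1, Cu(O2C-C4H3S) (copper thiophene-2-carboxylate, 5 mol %), non-meso N,N-bis(1-phenylethyl)-P,P-diphenylphosphinous amide (6 mol %; enantiomer giving the 3R ketone), Et2O, −30 °C, 12 h; aq. HCl
Reagents that add atoms: none
Why: syn-Hydroalumination gives the E-alkenylalane and the copper-catalysed asymmetric conjugate addition transfers the alkenyl group to one enantioface of the β-methyl enone, which sets the quaternary stereocentre (R) and installs a masked formyl group.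

**Step 2**
Reactants: 4 (3R)-3-[(1E)-3,3-dimethylbut-1-en-1-yl]-3-methylcyclopentan-1-one
Product: 6 (4R)-4-[(1E)-3,3-dimethylbut-1-en-1-yl]-4-methyl-2-(propan-2-yl)cyclopent-2-en-1-one, via aldol adduct 5 (not isolated)
Conditions: LiN(iPr)2 (1.1 equiv), THF, −78 °C; acetone (3 equiv), −78 °C; NH4Cl; crude 5, TsOH·H2O (0.3 equiv), PhMe, 110 °C (Dean–Stark)
Reagents that add atoms: acetone, CC(C)=O
Why: Directed aldol addition of the kinetic enolate (formed at the CH2 remote from the quaternary carbon) to acetone, then acid-catalysed dehydration and exo-to-endo isomerisation to the conjugated 2-isopropylcyclopent-2-enone, the double bond being able to enter the ring only on the side away from the quaternary carbon; no stereocentre is touched.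

**Step 3**
Reactants: 6 (4R)-4-[(1E)-3,3-dimethylbut-1-en-1-yl]-4-methyl-2-(propan-2-yl)cyclopent-2-en-1-one
Product: 7 (1S)-1-methyl-4-oxo-3-(propan-2-yl)cyclopent-2-ene-1-carbaldehyde
Conditions: O3, CH2Cl2/MeOH 4:1, pyridine (2 equiv), −78 °C, stopped when 6 is consumed; Me2S (5 equiv), −78 °C → rt
Reagents that add atoms: ozone, [O-][O+]=O
Why: Chemoselective ozonolysis, the isolated electron-rich E-alkene being cleaved much faster than the electron-poor enone double bond, which unmasks the non-enolisable quaternary aldehyde without affecting the stereocentre.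

**Step 4**
Reactants: 8 (+)-α-pinene, (1R,5R)-2,6,6-trimethylbicyclo[3.1.1]hept-2-ene
Product: 9 (−)-diisopinocampheylborane, bis[(1R,2S,3R,5R)-2,6,6-trimethylbicyclo[3.1.1]heptan-3-yl]borane
Conditions: BH3·SMe2 (0.5 equiv), THF, 0 °C, 3 d; crystals collected
Reagents that add atoms: borane–dimethyl sulfide, C[S+](C)[BH3-]
Why: Hydroboration, each B–H adding syn to the alkene face anti to the gem-dimethyl bridge with boron on the less substituted carbon, and crystallisation upgrades the enantiopurity of the dialkylborane.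

**Step 5**
Reactants: 9 (−)-diisopinocampheylborane
Product: 10 (−)-B-methoxydiisopinocampheylborane
Conditions: MeOH (1.0 equiv), Et2O, 0 °C → rt
Reagents that add atoms: methanol, CO
Why: Methanolysis of the B–H bond gives the borinate precursor of B-allyl reagents and leaves the terpene stereocentres untouched.

**Step 6**
Reactants: 11 3-chloro-2-methylprop-1-ene
Product: 12 (2-methylprop-2-en-1-yl)magnesium chloride
Conditions: Mg turnings, THF, 0 °C, slow addition
Reagents that add atoms: magnesium, [Mg]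
Why: Grignard formation by magnesium insertion into the allylic C–Cl bond, slow addition limiting Wurtz coupling.

**Step 7**
Reactants: 10 (−)-B-methoxydiisopinocampheylborane; 12 (2-methylprop-2-en-1-yl)magnesium chloride
Product: 13 (−)-B-(2-methylprop-2-en-1-yl)diisopinocampheylborane
Conditions: Et2O, −78 °C → rt, 1 h; Mg salts filtered off under argon; solution used at once
Reagents that add atoms: none
Why: Transmetalation, the Grignard reagent adding to boron and methoxide leaving as its magnesium salt, gives the chiral B-methallylborane that will deliver C-7, C-6 and the 6-methyl group.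

**Step 8**
Reactants: 7 (1S)-1-methyl-4-oxo-3-(propan-2-yl)cyclopent-2-ene-1-carbaldehyde; 13 (−)-B-(2-methylprop-2-en-1-yl)diisopinocampheylborane
Product: 14 (4S)-4-[(1S)-1-hydroxy-3-methylbut-3-en-1-yl]-4-methyl-2-(propan-2-yl)cyclopent-2-en-1-one
Conditions: 13 (1.5 equiv), Et2O, −78 °C, 4 h; MeOH at −78 °C; 2-aminoethanol, rt; filtration
Reagents that add atoms: none
Why: Brown asymmetric allylboration through a chair Zimmerman–Traxler transition state, the reagent from (+)-α-pinene adding the methallyl group to the Si face of the aldehyde under reagent control to give the 1S carbinol (the future C-8), the aldehyde reacting at −78 °C much faster than the enone carbonyl.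

**Step 9**
Reactants: 14 (4S)-4-[(1S)-1-hydroxy-3-methylbut-3-en-1-yl]-4-methyl-2-(propan-2-yl)cyclopent-2-en-1-one
Product: 15 (4S)-4-[(1S)-1-{[tert-butyl(dimethyl)silyl]oxy}-3-methylbut-3-en-1-yl]-4-methyl-2-(propan-2-yl)cyclopent-2-en-1-one
Conditions: TBSOTf (1.3 equiv), 2,6-lutidine (2.5 equiv), CH2Cl2, −78 → 0 °C
Reagents that add atoms: TBSOTf, CC(C)(C)[Si](C)(C)OS(=O)(=O)C(F)(F)F
Why: Silyl ether formation with the silyl triflate, needed for this hindered neopentyl-type hydroxyl, masks it through the later base, oxidation and acylation steps.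

**Step 10**
Reactants: 15 (4S)-4-[(1S)-1-{[tert-butyl(dimethyl)silyl]oxy}-3-methylbut-3-en-1-yl]-4-methyl-2-(propan-2-yl)cyclopent-2-en-1-one
Product: 16 (1R,4S)-4-[(1S)-1-{[tert-butyl(dimethyl)silyl]oxy}-3-methylbut-3-en-1-yl]-4-methyl-2-(propan-2-yl)cyclopent-2-en-1-ol
Conditions: (S)-2-methyl-CBS-oxazaborolidine (0.2 equiv), catecholborane (1.8 equiv), PhMe, −78 °C; MeOH
Reagents that add atoms: none
Why: Corey–Bakshi–Shibata reduction, in which the (S)-oxazaborolidine (enone C=C side as the large group) delivers hydride to give the 1R allylic alcohol with OH cis to the silyloxyalkyl arm, hydride approach anti to that arm being also substrate-preferred, while catecholborane spares the 1,1-disubstituted alkene.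

**Step 11**
Reactants: 16 (1R,4S)-4-[(1S)-1-{[tert-butyl(dimethyl)silyl]oxy}-3-methylbut-3-en-1-yl]-4-methyl-2-(propan-2-yl)cyclopent-2-en-1-ol
Product: 17 tert-butyl(dimethyl){[(1S)-3-methyl-1-[(1S,4R)-1-methyl-3-(propan-2-yl)-4-(prop-2-en-1-yloxy)cyclopent-2-en-1-yl]but-3-en-1-yl]oxy}silane
Conditions: NaH (1.5 equiv), allyl bromide (2 equiv), Bu4NI (0.1 equiv), THF/DMF 4:1, 0 °C → rt
Reagents that add atoms: allyl bromide, C=CCBr
Why: Williamson etherification of the sodium alkoxide with allyl bromide, with retention at the carbinol carbon.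

**Step 12**
Reactants: 17 tert-butyl(dimethyl){[(1S)-3-methyl-1-[(1S,4R)-1-methyl-3-(propan-2-yl)-4-(prop-2-en-1-yloxy)cyclopent-2-en-1-yl]but-3-en-1-yl]oxy}silane
Product: 18 1-[(1R,5S)-5-[(1S)-1-{[tert-butyl(dimethyl)silyl]oxy}-3-methylbut-3-en-1-yl]-5-methyl-2-(propan-2-yl)cyclopent-2-en-1-yl]prop-2-en-1-ol (both carbinol epimers)
Conditions: n-BuLi (1.5 equiv), THF, −78 °C, 2 h; NH4Cl at −78 °C
Reagents that add atoms: none
Why: [2,3]-Wittig rearrangement, in which lithiation at the unsubstituted allylic OCH2 and a suprafacial shift form the new C–C bond at the ring alkene terminus on the face that carried the oxygen, placing the hydroxyallyl arm cis to the silyloxyalkyl arm and trans to the methyl group (ring carbon 1R, by chirality transfer) and moving the double bond to the isopropyl-bearing position; the carbinol carbon forms as a mixture that step 13 removes.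

**Step 13**
Reactants: 18 1-[(1R,5S)-5-[(1S)-1-{[tert-butyl(dimethyl)silyl]oxy}-3-methylbut-3-en-1-yl]-5-methyl-2-(propan-2-yl)cyclopent-2-en-1-yl]prop-2-en-1-ol
Product: 20 (3aR,8S,8aS)-8-{[tert-butyl(dimethyl)silyl]oxy}-6,8a-dimethyl-3-(propan-2-yl)-3a,7,8,8a-tetrahydroazulen-4(1H)-one, via vinyl ketone 19 (not isolated)
Conditions: Dess–Martin periodinane (1.3 equiv), NaHCO3, CH2Cl2, 0 °C; filtration through silica; crude 19, second-generation Hoveyda–Grubbs catalyst (7 mol %), 1,4-benzoquinone (10 mol %), PhMe (3 mM), 80 °C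
Reagents that add atoms: none
Why: Dess–Martin oxidation converges both carbinol epimers to the vinyl ketone and ring-closing metathesis between its vinyl group and the 1,1-disubstituted methallyl alkene closes the seven-membered ring as a trisubstituted cycloheptenone, the two arms being cis on adjacent ring carbons and the hindered cyclopentene alkene staying out; base-free conditions keep the 3a stereocentre.

**Step 14**
Reactants: 20 (3aR,8S,8aS)-8-{[tert-butyl(dimethyl)silyl]oxy}-6,8a-dimethyl-3-(propan-2-yl)-3a,7,8,8a-tetrahydroazulen-4(1H)-one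
Product: 22 (2S,3R,3aS,8S,8aS)-8-{[tert-butyl(dimethyl)silyl]oxy}-3-hydroxy-6,8a-dimethyl-4-oxo-3-(propan-2-yl)-1,2,3,3a,4,7,8,8a-octahydroazulen-2-yl acetate, via diol 21 (not isolated)
Conditions: OsO4 (5 mol %), NMO (1.5 equiv), acetone/H2O 5:1, 0 °C → rt; Na2SO3; crude 21, Ac2O (2 equiv), pyridine, DMAP (0.1 equiv), CH2Cl2, 0 °C
Reagents that add atoms: OsO4, O=[Os](=O)(=O)=O; N-methylmorpholine N-oxide, C[N+]1([O-])CCOCC1; acetic anhydride, CC(=O)OC(C)=O
Why: Upjohn dihydroxylation then selective acetylation, OsO4 attacking the electron-rich trisubstituted cyclopentene alkene rather than the enone alkene and from the convex face of the cis-fused bicycle (syn to 3a-H and 8a-CH3), which sets C-2 and C-3 with both hydroxyls cis and the isopropyl group on the concave face, after which only the secondary hydroxyl is acetylated.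

**Step 15**
Reactants: 22 (2S,3R,3aS,8S,8aS)-8-{[tert-butyl(dimethyl)silyl]oxy}-3-hydroxy-6,8a-dimethyl-4-oxo-3-(propan-2-yl)-1,2,3,3a,4,7,8,8a-octahydroazulen-2-yl acetate
Product: 23 (2S,3R,3aR,4S,8S,8aS)-8-{[tert-butyl(dimethyl)silyl]oxy}-3,4-dihydroxy-6,8a-dimethyl-3-(propan-2-yl)-1,2,3,3a,4,7,8,8a-octahydroazulen-2-yl acetate
Conditions: NaBH4 (1.5 equiv), CeCl3·7H2O (1.5 equiv), MeOH, −78 → −40 °C
Reagents that add atoms: none
Why: Luche 1,2-reduction, hydride adding to the enone carbonyl from the convex face (syn to 3a-H, away from the isopropyl group) to give the 4S allylic alcohol, the acetate surviving at low temperature.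

**Step 16**
Reactants: 24 4-hydroxybenzoic acid
Product: 25 tert-butyl(dimethyl)silyl 4-{[tert-butyl(dimethyl)silyl]oxy}benzoate
Conditions: TBSCl (2.4 equiv), imidazole (5 equiv), DMF, rt
Reagents that add atoms: TBSCl, CC(C)(C)[Si](C)(C)Cl
Why: Imidazole-promoted silylation of both the phenol (silyl ether) and the carboxylic acid (silyl ester).

**Step 17**
Reactants: 25 tert-butyl(dimethyl)silyl 4-{[tert-butyl(dimethyl)silyl]oxy}benzoate
Product: 26 4-{[tert-butyl(dimethyl)silyl]oxy}benzoic acid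
Conditions: AcOH/THF/H2O 3:1:1, rt, 2 h
Reagents that add atoms: none
Why: Selective hydrolysis, the silyl ester being far more labile than the aryl silyl ether, so mild aqueous acid frees only the carboxylic acid.

**Step 18**
Reactants: 26 4-{[tert-butyl(dimethyl)silyl]oxy}benzoic acid
Product: 27 4-{[tert-butyl(dimethyl)silyl]oxy}benzoyl chloride
Conditions: (COCl)2 (1.5 equiv), DMF (cat.), CH2Cl2, 0 °C → rt; used crude
Reagents that add atoms: oxalyl chloride, O=C(Cl)C(Cl)=O
Why: Acid chloride formation through the Vilsmeier-type chloroiminium intermediate under conditions that keep the aryl silyl ether.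

**Step 19**
Reactants: 23 (2S,3R,3aR,4S,8S,8aS)-8-{[tert-butyl(dimethyl)silyl]oxy}-3,4-dihydroxy-6,8a-dimethyl-3-(propan-2-yl)-1,2,3,3a,4,7,8,8a-octahydroazulen-2-yl acetate; 27 4-{[tert-butyl(dimethyl)silyl]oxy}benzoyl chloride
Product: 28 (2S,3R,3aR,4S,8S,8aS)-2-(acetyloxy)-8-{[tert-butyl(dimethyl)silyl]oxy}-3-hydroxy-6,8a-dimethyl-3-(propan-2-yl)-1,2,3,3a,4,7,8,8a-octahydroazulen-4-yl 4-{[tert-butyl(dimethyl)silyl]oxy}benzoate
Conditions: 27 (1.5 equiv), Et3N (3 equiv), DMAP (0.3 equiv), CH2Cl2, 0 °C → rt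
Reagents that add atoms: none
Why: DMAP-catalysed acylation (nucleophilic catalysis) esterifies the secondary allylic hydroxyl with retention while the tertiary hydroxyl does not react.

**Step 20**
Reactants: 28 (2S,3R,3aR,4S,8S,8aS)-2-(acetyloxy)-8-{[tert-butyl(dimethyl)silyl]oxy}-3-hydroxy-6,8a-dimethyl-3-(propan-2-yl)-1,2,3,3a,4,7,8,8a-octahydroazulen-4-yl 4-{[tert-butyl(dimethyl)silyl]oxy}benzoate
Product: 29 (2S,3R,3aR,4S,8S,8aS)-2-(acetyloxy)-3,8-dihydroxy-6,8a-dimethyl-3-(propan-2-yl)-1,2,3,3a,4,7,8,8a-octahydroazulen-4-yl 4-hydroxybenzoate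
Conditions: HF·pyridine, pyridine, THF, 0 °C → rt
Reagents that add atoms: none
Why: Fluoride-mediated desilylation removes the aryl and the secondary alkyl silyl ether in one operation under buffered conditions that leave the acetate, the benzoate and the allylic C–O bond intact.

**Compound list**
1 | 3-methylcyclopent-2-en-1-one | CC1=CC(=O)CC1 | starting material
2 | 3,3-dimethylbut-1-yne | CC(C)(C)C#C | starting material
3 | [(1E)-3,3-dimethylbut-1-en-1-yl]bis(2-methylpropyl)alumane | CC(C)C[Al](CC(C)C)/C=C/C(C)(C)C | intermediate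
4 | (3R)-3-[(1E)-3,3-dimethylbut-1-en-1-yl]-3-methylcyclopentan-1-one | O=C1C[C@](C)(/C=C/C(C)(C)C)CC1 | intermediate
5 | (3R)-3-[(1E)-3,3-dimethylbut-1-en-1-yl]-5-(2-hydroxypropan-2-yl)-3-methylcyclopentan-1-one (C-5 epimers) | O=C1C[C@](C)(/C=C/C(C)(C)C)CC1C(C)(C)O | intermediate
6 | (4R)-4-[(1E)-3,3-dimethylbut-1-en-1-yl]-4-methyl-2-(propan-2-yl)cyclopent-2-en-1-one | O=C1C[C@](C)(/C=C/C(C)(C)C)C=C1C(C)C | intermediate
7 | (1S)-1-methyl-4-oxo-3-(propan-2-yl)cyclopent-2-ene-1-carbaldehyde | O=C1C[C@](C)(C=O)C=C1C(C)C | intermediate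
8 | (+)-α-pinene, (1R,5R)-2,6,6-trimethylbicyclo[3.1.1]hept-2-ene | CC1=CC[C@@H]2C[C@H]1C2(C)C | starting material
9 | (−)-diisopinocampheylborane | B([C@@H]1C[C@@H]2C[C@H]([C@H]1C)C2(C)C)[C@@H]1C[C@@H]2C[C@H]([C@H]1C)C2(C)C | intermediate
10 | (−)-B-methoxydiisopinocampheylborane | COB([C@@H]1C[C@@H]2C[C@H]([C@H]1C)C2(C)C)[C@@H]1C[C@@H]2C[C@H]([C@H]1C)C2(C)C | intermediate
11 | 3-chloro-2-methylprop-1-ene | CC(=C)CCl | starting material
12 | (2-methylprop-2-en-1-yl)magnesium chloride | CC(=C)C[Mg]Cl | intermediate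
13 | (−)-B-(2-methylprop-2-en-1-yl)diisopinocampheylborane | CC(=C)CB([C@@H]1C[C@@H]2C[C@H]([C@H]1C)C2(C)C)[C@@H]1C[C@@H]2C[C@H]([C@H]1C)C2(C)C | intermediate
14 | (4S)-4-[(1S)-1-hydroxy-3-methylbut-3-en-1-yl]-4-methyl-2-(propan-2-yl)cyclopent-2-en-1-one | O=C1C[C@](C)([C@@H](O)CC(C)=C)C=C1C(C)C | intermediate
15 | (4S)-4-[(1S)-1-{[tert-butyl(dimethyl)silyl]oxy}-3-methylbut-3-en-1-yl]-4-methyl-2-(propan-2-yl)cyclopent-2-en-1-one | O=C1C[C@](C)([C@@H](O[Si](C)(C)C(C)(C)C)CC(C)=C)C=C1C(C)C | intermediate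
16 | (1R,4S)-4-[(1S)-1-{[tert-butyl(dimethyl)silyl]oxy}-3-methylbut-3-en-1-yl]-4-methyl-2-(propan-2-yl)cyclopent-2-en-1-ol | O[C@@H]1C[C@](C)([C@@H](O[Si](C)(C)C(C)(C)C)CC(C)=C)C=C1C(C)C | intermediate
17 | tert-butyl(dimethyl){[(1S)-3-methyl-1-[(1S,4R)-1-methyl-3-(propan-2-yl)-4-(prop-2-en-1-yloxy)cyclopent-2-en-1-yl]but-3-en-1-yl]oxy}silane | C=CCO[C@@H]1C[C@](C)([C@@H](O[Si](C)(C)C(C)(C)C)CC(C)=C)C=C1C(C)C | intermediate
18 | 1-[(1R,5S)-5-[(1S)-1-{[tert-butyl(dimethyl)silyl]oxy}-3-methylbut-3-en-1-yl]-5-methyl-2-(propan-2-yl)cyclopent-2-en-1-yl]prop-2-en-1-ol (both carbinol epimers) | CC(C)C1=CC[C@](C)([C@@H](O[Si](C)(C)C(C)(C)C)CC(C)=C)[C@@H]1C(O)C=C | intermediate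
19 | 1-[(1R,5S)-5-[(1S)-1-{[tert-butyl(dimethyl)silyl]oxy}-3-methylbut-3-en-1-yl]-5-methyl-2-(propan-2-yl)cyclopent-2-en-1-yl]prop-2-en-1-one | CC(C)C1=CC[C@](C)([C@@H](O[Si](C)(C)C(C)(C)C)CC(C)=C)[C@@H]1C(=O)C=C | intermediate
20 | (3aR,8S,8aS)-8-{[tert-butyl(dimethyl)silyl]oxy}-6,8a-dimethyl-3-(propan-2-yl)-3a,7,8,8a-tetrahydroazulen-4(1H)-one | CC(C)C1=CC[C@]2(C)[C@@H](O[Si](C)(C)C(C)(C)C)CC(C)=CC(=O)[C@H]12 | intermediate
21 | (2S,3R,3aS,8S,8aS)-8-{[tert-butyl(dimethyl)silyl]oxy}-2,3-dihydroxy-6,8a-dimethyl-3-(propan-2-yl)-2,3,3a,7,8,8a-hexahydroazulen-4(1H)-one | O[C@H]1C[C@]2(C)[C@@H](O[Si](C)(C)C(C)(C)C)CC(C)=CC(=O)[C@@H]2[C@]1(O)C(C)C | intermediate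
22 | (2S,3R,3aS,8S,8aS)-8-{[tert-butyl(dimethyl)silyl]oxy}-3-hydroxy-6,8a-dimethyl-4-oxo-3-(propan-2-yl)-1,2,3,3a,4,7,8,8a-octahydroazulen-2-yl acetate | CC(=O)O[C@H]1C[C@]2(C)[C@@H](O[Si](C)(C)C(C)(C)C)CC(C)=CC(=O)[C@@H]2[C@]1(O)C(C)C | intermediate
23 | (2S,3R,3aR,4S,8S,8aS)-8-{[tert-butyl(dimethyl)silyl]oxy}-3,4-dihydroxy-6,8a-dimethyl-3-(propan-2-yl)-1,2,3,3a,4,7,8,8a-octahydroazulen-2-yl acetate | CC(=O)O[C@H]1C[C@]2(C)[C@@H](O[Si](C)(C)C(C)(C)C)CC(C)=C[C@H](O)[C@@H]2[C@]1(O)C(C)C | intermediate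
24 | 4-hydroxybenzoic acid | OC(=O)c1ccc(O)cc1 | starting material
25 | tert-butyl(dimethyl)silyl 4-{[tert-butyl(dimethyl)silyl]oxy}benzoate | CC(C)(C)[Si](C)(C)OC(=O)c1ccc(O[Si](C)(C)C(C)(C)C)cc1 | intermediate
26 | 4-{[tert-butyl(dimethyl)silyl]oxy}benzoic acid | CC(C)(C)[Si](C)(C)Oc1ccc(C(=O)O)cc1 | intermediate
27 | 4-{[tert-butyl(dimethyl)silyl]oxy}benzoyl chloride | CC(C)(C)[Si](C)(C)Oc1ccc(C(Cl)=O)cc1 | intermediate
28 | (2S,3R,3aR,4S,8S,8aS)-2-(acetyloxy)-8-{[tert-butyl(dimethyl)silyl]oxy}-3-hydroxy-6,8a-dimethyl-3-(propan-2-yl)-1,2,3,3a,4,7,8,8a-octahydroazulen-4-yl 4-{[tert-butyl(dimethyl)silyl]oxy}benzoate | CC(=O)O[C@H]1C[C@]2(C)[C@@H](O[Si](C)(C)C(C)(C)C)CC(C)=C[C@H](OC(=O)c3ccc(O[Si](C)(C)C(C)(C)C)cc3)[C@@H]2[C@]1(O)C(C)C | intermediate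
29 | (2S,3R,3aR,4S,8S,8aS)-2-(acetyloxy)-3,8-dihydroxy-6,8a-dimethyl-3-(propan-2-yl)-1,2,3,3a,4,7,8,8a-octahydroazulen-4-yl 4-hydroxybenzoate | CC(=O)O[C@H]1C[C@]2(C)[C@@H](O)CC(C)=C[C@H](OC(=O)c3ccc(O)cc3)[C@@H]2[C@]1(O)C(C)C | target

**Totals**
Total step count: 20.
Longest linear sequence: 13 steps (1, 2, 3, 8, 9, 10, 11, 12, 13, 14, 15, 19, 20; the borane branch 4, 5, 7 followed by 8–15, 19, 20 is equally long).

**Steps most likely to fail, with fallbacks**

Step 1 (asymmetric conjugate alkenylation of a cyclopentenone; conversion and ee are uncertain). The fallback gives up catalytic enantiocontrol and resolves later. It sets out from 1 and 2: alane 3 is added to 1 with achiral Ni(acac)2 (5 mol %, THF, −20 °C) to give racemic 3-[(1E)-3,3-dimethylbut-1-en-1-yl]-3-methylcyclopentan-1-one F1. The conditions of steps 2 and 3 then give racemic 4-[(1E)-3,3-dimethylbut-1-en-1-yl]-4-methyl-2-(propan-2-yl)cyclopent-2-en-1-one F2 and racemic 1-methyl-4-oxo-3-(propan-2-yl)cyclopent-2-ene-1-carbaldehyde F3. Reagent-controlled methallylboration of F3 with 13 (conditions of step 8) gives two diastereomers, 14 and (4R)-4-[(1S)-1-hydroxy-3-methylbut-3-en-1-yl]-4-methyl-2-(propan-2-yl)cyclopent-2-en-1-one F4, which are separated by chromatography. The route is rejoined at 14, at the cost of half the material.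

Step 2 (aldol addition to enolisable acetone and an exo-to-endo equilibrium that may not lie fully on the endocyclic side). The fallback installs the isopropyl group by cross-coupling instead of condensation. It sets out from 4: IBX in DMSO at 70 °C dehydrogenates the only side that has a β-hydrogen and gives (4R)-4-[(1E)-3,3-dimethylbut-1-en-1-yl]-4-methylcyclopent-2-en-1-one F5. Iodine and pyridine in CH2Cl2 give (4R)-4-[(1E)-3,3-dimethylbut-1-en-1-yl]-2-iodo-4-methylcyclopent-2-en-1-one F6. Negishi coupling with iPrZnBr and Pd(dppf)Cl2 (5 mol %, THF, 40 °C) rejoins the route at 6.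

Step 12 ([2,3]-Wittig rearrangement onto an alkene terminus next to a quaternary carbon; [1,2]-shift or wrong-site lithiation may compete). The fallback uses the tin–lithium exchange variant (Still–Wittig), which generates the carbanion regiospecifically, and builds the vinyl carbinol afterwards. It sets out from 16: KH and Bu3SnCH2I in THF give tributyl({[(1R,4S)-4-[(1S)-1-{[tert-butyl(dimethyl)silyl]oxy}-3-methylbut-3-en-1-yl]-4-methyl-2-(propan-2-yl)cyclopent-2-en-1-yl]oxy}methyl)stannane F7. n-BuLi in THF at −78 °C gives [(1R,5S)-5-[(1S)-1-{[tert-butyl(dimethyl)silyl]oxy}-3-methylbut-3-en-1-yl]-5-methyl-2-(propan-2-yl)cyclopent-2-en-1-yl]methanol F8 with the same suprafacial transfer. Dess–Martin oxidation gives (1R,5S)-5-[(1S)-1-{[tert-butyl(dimethyl)silyl]oxy}-3-methylbut-3-en-1-yl]-5-methyl-2-(propan-2-yl)cyclopent-2-ene-1-carbaldehyde F9. Vinylmagnesium bromide in THF at −78 °C rejoins the route at 18.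

**Further compounds**
F1 | step 1 | racemic 3-[(1E)-3,3-dimethylbut-1-en-1-yl]-3-methylcyclopentan-1-one | O=C1CC(C)(/C=C/C(C)(C)C)CC1
F2 | step 1 | racemic 4-[(1E)-3,3-dimethylbut-1-en-1-yl]-4-methyl-2-(propan-2-yl)cyclopent-2-en-1-one | O=C1CC(C)(/C=C/C(C)(C)C)C=C1C(C)C
F3 | step 1 | racemic 1-methyl-4-oxo-3-(propan-2-yl)cyclopent-2-ene-1-carbaldehyde | O=C1CC(C)(C=O)C=C1C(C)C
F4 | step 1 | (4R)-4-[(1S)-1-hydroxy-3-methylbut-3-en-1-yl]-4-methyl-2-(propan-2-yl)cyclopent-2-en-1-one | O=C1C[C@@](C)([C@@H](O)CC(C)=C)C=C1C(C)C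
F5 | step 2 | (4R)-4-[(1E)-3,3-dimethylbut-1-en-1-yl]-4-methylcyclopent-2-en-1-one | O=C1C[C@](C)(/C=C/C(C)(C)C)C=C1
F6 | step 2 | (4R)-4-[(1E)-3,3-dimethylbut-1-en-1-yl]-2-iodo-4-methylcyclopent-2-en-1-one | O=C1C[C@](C)(/C=C/C(C)(C)C)C=C1I
F7 | step 12 | tributyl({[(1R,4S)-4-[(1S)-1-{[tert-butyl(dimethyl)silyl]oxy}-3-methylbut-3-en-1-yl]-4-methyl-2-(propan-2-yl)cyclopent-2-en-1-yl]oxy}methyl)stannane | CCCC[Sn](CCCC)(CCCC)CO[C@@H]1C[C@](C)([C@@H](O[Si](C)(C)C(C)(C)C)CC(C)=C)C=C1C(C)C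
F8 | step 12 | [(1R,5S)-5-[(1S)-1-{[tert-butyl(dimethyl)silyl]oxy}-3-methylbut-3-en-1-yl]-5-methyl-2-(propan-2-yl)cyclopent-2-en-1-yl]methanol | CC(C)C1=CC[C@](C)([C@@H](O[Si](C)(C)C(C)(C)C)CC(C)=C)[C@@H]1CO
F9 | step 12 | (1R,5S)-5-[(1S)-1-{[tert-butyl(dimethyl)silyl]oxy}-3-methylbut-3-en-1-yl]-5-methyl-2-(propan-2-yl)cyclopent-2-ene-1-carbaldehyde | CC(C)C1=CC[C@](C)([C@@H](O[Si](C)(C)C(C)(C)C)CC(C)=C)[C@@H]1C=O
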